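**Retrosynthetic overview**
- The target comes from a silyl-protected adduct whose flavanone C4 is still a 1,3-dithiane; the dithiane is unmasked and the silyl ethers removed last.
- The cyclohexene (last ring formed) comes from an exo Diels–Alder reaction of a 2'-hydroxychalcone with an (E)-aryl-3-methylbutadiene under a chiral borate; the diene is installed by Suzuki coupling on an aryl bromide.
- The pyran ring C (formed before the cyclohexene) is closed by intramolecular Mitsunobu etherification with inversion.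
- Key C3–C4 bond of the flavanone: a lithiated 2-aryl-1,3-dithiane (acyl anion of 2,4-dihydroxybenzaldehyde) opens an (R)-aryl oxirane; the dithiane then stays on as a lock against retro-oxa-Michael racemisation.
- The oxirane comes from asymmetric transfer hydrogenation of an α-chloro ketone made from 4-bromoresorcinol; the dienophile comes from a Claisen–Schmidt condensation.

Assumption: the VANOL enantiomer is taken to be the one whose borate gives the (1R,5S,6R) cycloadduct series.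

**Step 1**
Reactants: 1 4-bromobenzene-1,3-diol; 2 chloroacetyl chloride
Product: 3 1-(5-bromo-2,4-dihydroxyphenyl)-2-chloroethan-1-one
Conditions: AlCl3 (3 equiv), 1,2-dichloroethane, 0 to 60 °C; then 1 M HCl
Reagents that add atoms: none
Why: Friedel–Crafts acylation goes to C6, the only position para to one hydroxyl and ortho to the other without being flanked by both, which gives the ring B pattern with the two-carbon unit in place.

**Step 2**
Reactants: 3 1-(5-bromo-2,4-dihydroxyphenyl)-2-chloroethan-1-one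
Product: 4 1-[5-bromo-2,4-bis(triisopropylsilyloxy)phenyl]-2-chloroethan-1-one
Conditions: triisopropylsilyl triflate (2.3 equiv), 2,6-lutidine, CH2Cl2, 0 °C to rt
Reagents that add atoms: triisopropylsilyl trifluoromethanesulfonate, CC(C)[Si](OS(=O)(=O)C(F)(F)F)(C(C)C)C(C)C
Why: Phenol silylation with a hindered base that the phenacyl chloride cannot alkylate installs fluoride-labile groups bulky enough to resist later O-to-O silyl migration.

**Step 3**
Reactants: 4 1-[5-bromo-2,4-bis(triisopropylsilyloxy)phenyl]-2-chloroethan-1-one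
Product: 5 (1R)-1-[5-bromo-2,4-bis(triisopropylsilyloxy)phenyl]-2-chloroethan-1-ol
Conditions: RuCl[(S,S)-TsDPEN](p-cymene) (1 mol %), HCO2H/Et3N (5:2), EtOAc, 28 °C
Reagents that add atoms: none
Why: Noyori asymmetric transfer hydrogenation delivers hydride to one ketone face (aryl recognised by the CH/π contact of the catalyst) and sets the (R)-carbinol that becomes flavanone C2.

**Step 4**
Reactants: 6 2,4-dihydroxybenzaldehyde
Product: 7 2-hydroxy-4-(triisopropylsilyloxy)benzaldehyde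
Conditions: triisopropylsilyl chloride (1.05 equiv), imidazole, CH2Cl2, 0 °C
Reagents that add atoms: triisopropylsilyl chloride, CC(C)[Si](Cl)(C(C)C)C(C)C
Why: Chemoselective silylation, because the 2-hydroxyl is tied up in a hydrogen bond to the aldehyde and only the 4-hydroxyl reacts.

**Step 5**
Reactants: 7 2-hydroxy-4-(triisopropylsilyloxy)benzaldehyde; 8 propane-1,3-dithiol
Product: 9 2-(1,3-dithian-2-yl)-5-(triisopropylsilyloxy)phenol
Conditions: BF3·OEt2 (10 mol %), CH2Cl2, 0 °C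
Reagents that add atoms: none
Why: Lewis-acid-catalysed dithioacetalisation turns the aldehyde carbon into a latent acyl anion (Corey–Seebach dithiane).

**Step 6**
Reactants: 9 2-(1,3-dithian-2-yl)-5-(triisopropylsilyloxy)phenol; 5 (1R)-1-[5-bromo-2,4-bis(triisopropylsilyloxy)phenyl]-2-chloroethan-1-ol
Product: 12 (1S)-1-[5-bromo-2,4-bis(triisopropylsilyloxy)phenyl]-2-{2-[2-hydroxy-4-(triisopropylsilyloxy)phenyl]-1,3-dithian-2-yl}ethan-1-ol, via dilithiated phenol-dithiane 10 (not isolated), via aryl oxirane 11 (not isolated)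
Conditions: 9 (1.3 equiv), n-BuLi (2.05 equiv per 9), THF, −78 to −20 °C; separately 5, LiN(SiMe3)2 (1.05 equiv), THF, −78 to 0 °C; combine, −20 to 10 °C; aq NH4Cl
Reagents that add atoms: none
Why: Corey–Seebach umpolung, in which the dithiane carbanion (acyl-anion equivalent of the ring A aldehyde, its phenol carried as the lithium phenoxide) opens the oxirane at the CH2 terminus by SN2, so two formerly electrophilic carbons are joined and the carbinol centre from step 3 is untouched (R oxirane to S alcohol is a priority change only).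

**Step 7**
Reactants: 12 (1S)-1-[5-bromo-2,4-bis(triisopropylsilyloxy)phenyl]-2-{2-[2-hydroxy-4-(triisopropylsilyloxy)phenyl]-1,3-dithian-2-yl}ethan-1-ol
Product: 13 (2R)-2-[5-bromo-2,4-bis(triisopropylsilyloxy)phenyl]-7-(triisopropylsilyloxy)spiro[chromane-4,2'-[1,3]dithiane]
Conditions: PPh3, DIAD, toluene, −20 to 0 °C
Reagents that add atoms: none
Why: Intramolecular Mitsunobu etherification (6-exo-tet) in which the phenol displaces the activated benzylic alcohol with inversion to give the (2R) chroman, while the dithioketal blocks the β-elimination a free ketone would undergo.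

**Step 8**
Reactants: 14 2-methylbut-1-en-3-yne; 15 pinacolborane
Product: 16 4,4,5,5-tetramethyl-2-[(1E)-3-methylbuta-1,3-dien-1-yl]-1,3,2-dioxaborolane
Conditions: Cp2Zr(H)Cl (5 mol %), Et3N (10 mol %), neat, 60 °C
Reagents that add atoms: none
Why: Zirconium-catalysed syn-hydroboration of the terminal alkyne gives the (E)-dienyl boronate with boron at the terminal carbon.

**Step 9**
Reactants: 13 (2R)-2-[5-bromo-2,4-bis(triisopropylsilyloxy)phenyl]-7-(triisopropylsilyloxy)spiro[chromane-4,2'-[1,3]dithiane]; 16 4,4,5,5-tetramethyl-2-[(1E)-3-methylbuta-1,3-dien-1-yl]-1,3,2-dioxaborolane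
Product: 17 (2R)-2-{5-[(1E)-3-methylbuta-1,3-dien-1-yl]-2,4-bis(triisopropylsilyloxy)phenyl}-7-(triisopropylsilyloxy)spiro[chromane-4,2'-[1,3]dithiane]
Conditions: Pd(OAc)2 (5 mol %), SPhos (10 mol %), K3PO4, toluene/H2O, 60 °C
Reagents that add atoms: none
Why: Suzuki–Miyaura coupling keeps the (E)-alkene geometry, and the masked chroman cannot undergo base-induced retro-oxa-Michael opening, so C2 is safe under the basic conditions.

**Step 10**
Reactants: 18 1-(2,4-dihydroxyphenyl)ethan-1-one; 6 2,4-dihydroxybenzaldehyde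
Product: 19 (2E)-1,3-bis(2,4-dihydroxyphenyl)prop-2-en-1-one
Conditions: KOH (50 % aq), EtOH, rt, 48 h; then 1 M HCl to pH 4
Reagents that add atoms: none
Why: Claisen–Schmidt condensation gives the (E)-enone; the phenoxides slow the reaction and lower the yield but do not stop it.

**Step 11**
Reactants: 19 (2E)-1,3-bis(2,4-dihydroxyphenyl)prop-2-en-1-one
Product: 20 (2E)-3-[2,4-bis(tert-butyldimethylsilyloxy)phenyl]-1-[4-(tert-butyldimethylsilyloxy)-2-hydroxyphenyl]prop-2-en-1-one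
Conditions: tert-butyldimethylsilyl chloride (3.3 equiv), imidazole, DMF, 0 °C
Reagents that add atoms: tert-butyldimethylsilyl chloride, CC(C)(C)[Si](C)(C)Cl
Why: The three free phenols are silylated while the 2'-hydroxyl, chelated to the ketone, stays free as the handle for boron activation.

**Step 12**
Reactants: 17 (2R)-2-{5-[(1E)-3-methylbuta-1,3-dien-1-yl]-2,4-bis(triisopropylsilyloxy)phenyl}-7-(triisopropylsilyloxy)spiro[chromane-4,2'-[1,3]dithiane]; 20 (2E)-3-[2,4-bis(tert-butyldimethylsilyloxy)phenyl]-1-[4-(tert-butyldimethylsilyloxy)-2-hydroxyphenyl]prop-2-en-1-one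
Product: 21 [4-(tert-butyldimethylsilyloxy)-2-hydroxyphenyl]{(1R,2R,6S)-6-[2,4-bis(tert-butyldimethylsilyloxy)phenyl]-4-methyl-2-{2,4-bis(triisopropylsilyloxy)-5-[(2R)-7-(triisopropylsilyloxy)spiro[chromane-4,2'-[1,3]dithian]-2-yl]phenyl}cyclohex-3-en-1-yl}methanone
Conditions: borate pre-formed from VANOL of the required handedness, BH3·THF and AcOH (0.3 equiv), 5 Å MS, PhCF3, rt to 40 °C
Reagents that add atoms: none
Why: Diels–Alder reaction of the boron-chelated 2'-hydroxychalcone in which ortho regiochemistry joins diene C1 to the enone α-carbon, the (E)-enone fixes the aroyl/aryl trans relation, the exo approach puts the aroyl group trans to the ring B aryl, and the chiral borate shields one enone face to set all three ring centres; the endo isomer is removed by chromatography.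

**Step 13**
Reactants: 21 the dithiane-masked cycloadduct of step 12
Product: 22 (2R)-2-{5-[(1R,5S,6R)-6-[4-(tert-butyldimethylsilyloxy)-2-hydroxybenzoyl]-5-[2,4-bis(tert-butyldimethylsilyloxy)phenyl]-3-methylcyclohex-2-en-1-yl]-2,4-bis(triisopropylsilyloxy)phenyl}-7-(triisopropylsilyloxy)-2,3-dihydro-4H-chromen-4-one
Conditions: MeI (10 equiv), CaCO3, MeCN/H2O (9:1), 45 °C
Reagents that add atoms: water, O
Why: Alkylative dithioketal hydrolysis (S-methylation, then water capture of the benzylic thionium ion) releases the ketone under near-neutral conditions that leave flavanone C2, the silyl ethers and the alkene intact.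

**Step 14**
Reactants: 22 the hexasilylated flavanone adduct of step 13
Product: 23 (2R)-2-{5-[(1R,5S,6R)-6-(2,4-dihydroxybenzoyl)-5-(2,4-dihydroxyphenyl)-3-methylcyclohex-2-en-1-yl]-2,4-dihydroxyphenyl}-7-hydroxy-2,3-dihydro-4H-chromen-4-one
Conditions: Bu4NF (7 equiv), AcOH (7 equiv), THF, 0 °C; pH 7 buffer work-up
Reagents that add atoms: none
Why: Buffered fluoride desilylation cleaves all six aryl silyl ethers at 0 °C without acid or base strong enough to open the flavanone or epimerise C2, and gives the target.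

**Compound list**
1 | 4-bromobenzene-1,3-diol | Oc1ccc(Br)c(O)c1 | starting material
2 | chloroacetyl chloride | ClCC(=O)Cl | starting material
3 | 1-(5-bromo-2,4-dihydroxyphenyl)-2-chloroethan-1-one | O=C(CCl)c1cc(Br)c(O)cc1O | intermediate
4 | 1-[5-bromo-2,4-bis(triisopropylsilyloxy)phenyl]-2-chloroethan-1-one | O=C(CCl)c1cc(Br)c(O[Si](C(C)C)(C(C)C)C(C)C)cc1O[Si](C(C)C)(C(C)C)C(C)C | intermediate
5 | (1R)-1-[5-bromo-2,4-bis(triisopropylsilyloxy)phenyl]-2-chloroethan-1-ol | O[C@@H](CCl)c1cc(Br)c(O[Si](C(C)C)(C(C)C)C(C)C)cc1O[Si](C(C)C)(C(C)C)C(C)C | intermediate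
6 | 2,4-dihydroxybenzaldehyde | O=Cc1ccc(O)cc1O | starting material
7 | 2-hydroxy-4-(triisopropylsilyloxy)benzaldehyde | O=Cc1ccc(O[Si](C(C)C)(C(C)C)C(C)C)cc1O | intermediate
8 | propane-1,3-dithiol | SCCCS | starting material
9 | 2-(1,3-dithian-2-yl)-5-(triisopropylsilyloxy)phenol | Oc1cc(O[Si](C(C)C)(C(C)C)C(C)C)ccc1C1SCCCS1 | intermediate
10 | dilithium 2-(1,3-dithian-2-id-2-yl)-5-(triisopropylsilyloxy)phenolate | [Li+].[Li+].[O-]c1cc(O[Si](C(C)C)(C(C)C)C(C)C)ccc1[C-]1SCCCS1 | intermediate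
11 | (2R)-2-[5-bromo-2,4-bis(triisopropylsilyloxy)phenyl]oxirane | C1O[C@@H]1c1cc(Br)c(O[Si](C(C)C)(C(C)C)C(C)C)cc1O[Si](C(C)C)(C(C)C)C(C)C | intermediate
12 | (1S)-1-[5-bromo-2,4-bis(triisopropylsilyloxy)phenyl]-2-{2-[2-hydroxy-4-(triisopropylsilyloxy)phenyl]-1,3-dithian-2-yl}ethan-1-ol | O[C@@H](CC1(SCCCS1)c1ccc(O[Si](C(C)C)(C(C)C)C(C)C)cc1O)c1cc(Br)c(O[Si](C(C)C)(C(C)C)C(C)C)cc1O[Si](C(C)C)(C(C)C)C(C)C | intermediate
13 | (2R)-2-[5-bromo-2,4-bis(triisopropylsilyloxy)phenyl]-7-(triisopropylsilyloxy)spiro[chromane-4,2'-[1,3]dithiane] | Brc1cc([C@H]2CC3(SCCCS3)c3ccc(O[Si](C(C)C)(C(C)C)C(C)C)cc3O2)c(O[Si](C(C)C)(C(C)C)C(C)C)cc1O[Si](C(C)C)(C(C)C)C(C)C | intermediate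
14 | 2-methylbut-1-en-3-yne | C=C(C)C#C | starting material
15 | pinacolborane (4,4,5,5-tetramethyl-1,3,2-dioxaborolane) | B1OC(C)(C)C(C)(C)O1 | starting material
16 | 4,4,5,5-tetramethyl-2-[(1E)-3-methylbuta-1,3-dien-1-yl]-1,3,2-dioxaborolane | C=C(C)/C=C/B1OC(C)(C)C(C)(C)O1 | intermediate
17 | (2R)-2-{5-[(1E)-3-methylbuta-1,3-dien-1-yl]-2,4-bis(triisopropylsilyloxy)phenyl}-7-(triisopropylsilyloxy)spiro[chromane-4,2'-[1,3]dithiane] | C=C(C)/C=C/c1cc([C@H]2CC3(SCCCS3)c3ccc(O[Si](C(C)C)(C(C)C)C(C)C)cc3O2)c(O[Si](C(C)C)(C(C)C)C(C)C)cc1O[Si](C(C)C)(C(C)C)C(C)C | intermediate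
18 | 1-(2,4-dihydroxyphenyl)ethan-1-one | CC(=O)c1ccc(O)cc1O | starting material
19 | (2E)-1,3-bis(2,4-dihydroxyphenyl)prop-2-en-1-one | O=C(/C=C/c1ccc(O)cc1O)c1ccc(O)cc1O | intermediate
20 | (2E)-3-[2,4-bis(tert-butyldimethylsilyloxy)phenyl]-1-[4-(tert-butyldimethylsilyloxy)-2-hydroxyphenyl]prop-2-en-1-one | O=C(/C=C/c1ccc(O[Si](C)(C)C(C)(C)C)cc1O[Si](C)(C)C(C)(C)C)c1ccc(O[Si](C)(C)C(C)(C)C)cc1O | intermediate
21 | [4-(tert-butyldimethylsilyloxy)-2-hydroxyphenyl]{(1R,2R,6S)-6-[2,4-bis(tert-butyldimethylsilyloxy)phenyl]-4-methyl-2-{2,4-bis(triisopropylsilyloxy)-5-[(2R)-7-(triisopropylsilyloxy)spiro[chromane-4,2'-[1,3]dithian]-2-yl]phenyl}cyclohex-3-en-1-yl}methanone | CC1=C[C@@H](c2cc([C@H]3CC4(SCCCS4)c4ccc(O[Si](C(C)C)(C(C)C)C(C)C)cc4O3)c(O[Si](C(C)C)(C(C)C)C(C)C)cc2O[Si](C(C)C)(C(C)C)C(C)C)[C@H](C(=O)c2ccc(O[Si](C)(C)C(C)(C)C)cc2O)[C@@H](c2ccc(O[Si](C)(C)C(C)(C)C)cc2O[Si](C)(C)C(C)(C)C)C1 | intermediate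
22 | (2R)-2-{5-[(1R,5S,6R)-6-[4-(tert-butyldimethylsilyloxy)-2-hydroxybenzoyl]-5-[2,4-bis(tert-butyldimethylsilyloxy)phenyl]-3-methylcyclohex-2-en-1-yl]-2,4-bis(triisopropylsilyloxy)phenyl}-7-(triisopropylsilyloxy)-2,3-dihydro-4H-chromen-4-one | CC1=C[C@@H](c2cc([C@H]3CC(=O)c4ccc(O[Si](C(C)C)(C(C)C)C(C)C)cc4O3)c(O[Si](C(C)C)(C(C)C)C(C)C)cc2O[Si](C(C)C)(C(C)C)C(C)C)[C@H](C(=O)c2ccc(O[Si](C)(C)C(C)(C)C)cc2O)[C@@H](c2ccc(O[Si](C)(C)C(C)(C)C)cc2O[Si](C)(C)C(C)(C)C)C1 | intermediate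
23 | (2R)-2-{5-[(1R,5S,6R)-6-(2,4-dihydroxybenzoyl)-5-(2,4-dihydroxyphenyl)-3-methylcyclohex-2-en-1-yl]-2,4-dihydroxyphenyl}-7-hydroxy-2,3-dihydro-4H-chromen-4-one | CC1=C[C@@H](c2cc([C@H]3CC(=O)c4ccc(O)cc4O3)c(O)cc2O)[C@H](C(=O)c2ccc(O)cc2O)[C@@H](c2ccc(O)cc2O)C1 | target

**Step count**
Total steps: 14. Longest linear sequence: 9 steps (1, 2, 3, 6, 7, 9, 12, 13, 14).

**Steps most likely to fail, with fallbacks**

Step 12 (cycloaddition). The hindered silyl ethers and the sulfur-bearing diene may give poor exo or facial selectivity; exo and endo adducts are expected in comparable amounts even when it works. The fallback runs the cycloaddition on free phenols with an enzyme. It sets out from 17, which is unmasked (MeI, CaCO3, aqueous MeCN) to (2R)-2-{5-[(1E)-3-methylbuta-1,3-dien-1-yl]-2,4-bis(triisopropylsilyloxy)phenyl}-7-(triisopropylsilyloxy)-2,3-dihydro-4H-chromen-4-one F9. Desilylation (Bu4NF/AcOH, 0 °C) gives (2R)-2-{2,4-dihydroxy-5-[(1E)-3-methylbuta-1,3-dien-1-yl]phenyl}-7-hydroxy-2,3-dihydro-4H-chromen-4-one F10, used at once. F10 and the unprotected chalcone 19 are incubated with an exo-selective, FAD-dependent Diels–Alderase of the Morus alba MaDA family (pH 8 buffer, 30 to 50 °C). This gives the all-trans adduct of natural configuration and comes back to the route at the target 23.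

Step 6 (dithiane anion with the oxirane made in the flask). Benzylic attack, rearrangement of the electron-rich oxirane or silyl migration to the new alkoxide may compete. The fallback makes the same C3–C4 bond catalytically and intramolecularly. It sets out from 5 and 7, which are joined by Mitsunobu etherification (PPh3, DIAD, inversion) to 2-{(1S)-1-[5-bromo-2,4-bis(triisopropylsilyloxy)phenyl]-2-chloroethoxy}-4-(triisopropylsilyloxy)benzaldehyde F1. A thiazolium-derived carbene (3-benzyl-5-(2-hydroxyethyl)-4-methylthiazolium chloride, DBU, NaI, THF) converts the aldehyde into a Breslow intermediate that displaces the primary halide. This gives (2R)-2-[5-bromo-2,4-bis(triisopropylsilyloxy)phenyl]-7-(triisopropylsilyloxy)-2,3-dihydro-4H-chromen-4-one F2. Dithioketalisation of F2 with 8 (BF3·OEt2) comes back to the route at 13.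

Step 7 (Mitsunobu closure). The benzylic centre carries two silyloxy donors and may partly ionise, eroding the ee. The fallback leaves the benzylic C–O bond intact and forms the aryl C–O bond instead, with retention. It sets out from 4, reduced with RuCl[(R,R)-TsDPEN](p-cymene) to (1S)-1-[5-bromo-2,4-bis(triisopropylsilyloxy)phenyl]-2-chloroethan-1-ol F3. Commercial 2-bromo-4-hydroxybenzaldehyde is silylated to 2-bromo-4-(triisopropylsilyloxy)benzaldehyde F4 and converted with 8 into 2-[2-bromo-4-(triisopropylsilyloxy)phenyl]-1,3-dithiane F5. LiN(iPr)2 gives lithium 2-[2-bromo-4-(triisopropylsilyloxy)phenyl]-1,3-dithian-2-ide F6. F6 opens (2S)-2-[5-bromo-2,4-bis(triisopropylsilyloxy)phenyl]oxirane F7, made in the flask from F3 with LiN(SiMe3)2. The product is (1R)-1-[5-bromo-2,4-bis(triisopropylsilyloxy)phenyl]-2-{2-[2-bromo-4-(triisopropylsilyloxy)phenyl]-1,3-dithian-2-yl}ethan-1-ol F8. Intramolecular O-arylation (copper monoiodide, 1,10-phenanthroline, Cs2CO3, toluene, 90 °C) closes the pyran ring and comes back to the route at 13.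

**Further compounds**
F1 | step 6 | 2-{(1S)-1-[5-bromo-2,4-bis(triisopropylsilyloxy)phenyl]-2-chloroethoxy}-4-(triisopropylsilyloxy)benzaldehyde | O=Cc1ccc(O[Si](C(C)C)(C(C)C)C(C)C)cc1O[C@H](CCl)c1cc(Br)c(O[Si](C(C)C)(C(C)C)C(C)C)cc1O[Si](C(C)C)(C(C)C)C(C)C
F2 | step 6 | (2R)-2-[5-bromo-2,4-bis(triisopropylsilyloxy)phenyl]-7-(triisopropylsilyloxy)-2,3-dihydro-4H-chromen-4-one | Brc1cc([C@H]2CC(=O)c3ccc(O[Si](C(C)C)(C(C)C)C(C)C)cc3O2)c(O[Si](C(C)C)(C(C)C)C(C)C)cc1O[Si](C(C)C)(C(C)C)C(C)C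
F3 | step 7 | (1S)-1-[5-bromo-2,4-bis(triisopropylsilyloxy)phenyl]-2-chloroethan-1-ol | O[C@H](CCl)c1cc(Br)c(O[Si](C(C)C)(C(C)C)C(C)C)cc1O[Si](C(C)C)(C(C)C)C(C)C
F4 | step 7 | 2-bromo-4-(triisopropylsilyloxy)benzaldehyde | O=Cc1ccc(O[Si](C(C)C)(C(C)C)C(C)C)cc1Br
F5 | step 7 | 2-[2-bromo-4-(triisopropylsilyloxy)phenyl]-1,3-dithiane | Brc1cc(O[Si](C(C)C)(C(C)C)C(C)C)ccc1C1SCCCS1
F6 | step 7 | lithium 2-[2-bromo-4-(triisopropylsilyloxy)phenyl]-1,3-dithian-2-ide | [Li+].Brc1cc(O[Si](C(C)C)(C(C)C)C(C)C)ccc1[C-]1SCCCS1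
F7 | step 7 | (2S)-2-[5-bromo-2,4-bis(triisopropylsilyloxy)phenyl]oxirane | C1O[C@H]1c1cc(Br)c(O[Si](C(C)C)(C(C)C)C(C)C)cc1O[Si](C(C)C)(C(C)C)C(C)C
F8 | step 7 | (1R)-1-[5-bromo-2,4-bis(triisopropylsilyloxy)phenyl]-2-{2-[2-bromo-4-(triisopropylsilyloxy)phenyl]-1,3-dithian-2-yl}ethan-1-ol | O[C@H](CC1(SCCCS1)c1ccc(O[Si](C(C)C)(C(C)C)C(C)C)cc1Br)c1cc(Br)c(O[Si](C(C)C)(C(C)C)C(C)C)cc1O[Si](C(C)C)(C(C)C)C(C)C
F9 | step 12 | (2R)-2-{5-[(1E)-3-methylbuta-1,3-dien-1-yl]-2,4-bis(triisopropylsilyloxy)phenyl}-7-(triisopropylsilyloxy)-2,3-dihydro-4H-chromen-4-one | C=C(C)/C=C/c1cc([C@H]2CC(=O)c3ccc(O[Si](C(C)C)(C(C)C)C(C)C)cc3O2)c(O[Si](C(C)C)(C(C)C)C(C)C)cc1O[Si](C(C)C)(C(C)C)C(C)C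
F10 | step 12 | (2R)-2-{2,4-dihydroxy-5-[(1E)-3-methylbuta-1,3-dien-1-yl]phenyl}-7-hydroxy-2,3-dihydro-4H-chromen-4-one | C=C(C)/C=C/c1cc([C@H]2CC(=O)c3ccc(O)cc3O2)c(O)cc1O
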